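**Plan**
- First cut: the bond between the diarylmethane CH2 and the ipso carbon of the 4-hydroxyphenyl ring (ring C). The CH2 is raised to a CH bearing morpholine as a temporary helper. This leads back to a ring-A aldehyde, morpholine and an arylboronic acid, joined in a three-component Petasis borono-Mannich reaction.
- Enabling feature: the free phenol O–H on the ring-A carbon directly next to the carbon that carries the CH2. At the aldehyde level this pair is a salicylaldehyde, whose phenoxide O binds boron and delivers the aryl group to the adjacent iminium carbon.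
- Second cut: ring A C–CH2 of the ethano bridge, made as an aryl–vinyl bond by a Heck reaction. Third cut: one O–CH3, removed by formyl-directed demethylation of a symmetrical 2,6-dimethoxybenzaldehyde, which differentiates OH from OMe.
- Forward order: no ring is formed, since all three benzene rings are bought. Ring A is desymmetrised, ring B is attached (Heck), ring C is attached (Petasis), and one hydrogenation removes the alkene, both benzyl ethers and the morpholine.
- Stereochemistry: the target is achiral. The only stereocentre on the way (the benzhydryl CH of the Petasis adduct) is made racemic and erased in the last step, as is the E-alkene.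

Key step: step 4

Remark: the target has no stereocentre, stereogenic axis or C=C bond, so the single-enantiomer requirement needs no stereocontrol. Compound 1 is taken as a catalogue compound.

**Step 1**
Reactants: 1 4-bromo-2,6-dimethoxybenzaldehyde
Product: 3 4-bromo-2-hydroxy-6-methoxybenzaldehyde, via (5-bromo-2-formyl-3-methoxyphenoxy)dichloroborane 2 (not isolated)
Conditions: BCl3 (1.1 equiv), CH2Cl2, −78 °C → 0 °C; then aqueous work-up
Reagents that add atoms: none
Why: Chelation-directed mono-O-demethylation, in which BCl3 bridges the formyl O and one of the two equivalent flanking OMe groups, chloride removes that methyl, and the six-membered boron chelate 2 blocks a second cleavage; it is run before any BCl3-labile benzyl ether is present.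

**Step 2**
Reactants: 4 2-(benzyloxy)benzaldehyde
Product: 5 1-(benzyloxy)-2-vinylbenzene
Conditions: Ph3PCH3Br, KOtBu, THF, 0 °C → rt
Reagents that add atoms: methyltriphenylphosphonium bromide, C[P+](c1ccccc1)(c1ccccc1)c1ccccc1.[Br-]
Why: Wittig methylenation of a non-enolisable aromatic aldehyde with an unstabilised ylide, to which the benzyl ether is inert.

**Step 3**
Reactants: 3 4-bromo-2-hydroxy-6-methoxybenzaldehyde; 5 1-(benzyloxy)-2-vinylbenzene
Product: 6 4-{(E)-2-[2-(benzyloxy)phenyl]ethenyl}-2-hydroxy-6-methoxybenzaldehyde
Conditions: Pd(OAc)2 (cat.), P(o-tol)3 (cat.), Et3N, DMF, 100 °C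
Reagents that add atoms: none
Why: Heck reaction of an aryl bromide activated by the para formyl group with a styrene, where insertion at the terminal alkene carbon and syn β-hydride elimination should give the E-stilbene, as known for bromosalicylaldehydes with a free OH.

**Step 4**
Reactants: 6 4-{(E)-2-[2-(benzyloxy)phenyl]ethenyl}-2-hydroxy-6-methoxybenzaldehyde; 7 morpholine; 8 4-(benzyloxy)phenylboronic acid
Product: 10 (±)-2-{[4-(benzyloxy)phenyl](morpholin-4-yl)methyl}-5-{(E)-2-[2-(benzyloxy)phenyl]ethenyl}-3-methoxyphenol, via zwitterionic iminium aryloxy(aryl)dihydroxyboronate 9 (not isolated)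
Conditions: 7 (1.3 equiv), 8 (1.5 equiv), 4 Å MS, 1,4-dioxane, 90 °C; aqueous work-up
Reagents that add atoms: none
Why: Morpholine condenses with the formyl group of 6 to an iminium phenoxide, the phenoxide O on the neighbouring ring-A carbon binds the boron of 8 to give the tetracoordinate boronate 9, the electron-rich aryl group migrates by its ipso carbon from boron to the iminium carbon through a six-membered transition state (C=N carbon, two ring-A carbons, O, B, ipso C), and work-up hydrolyses the O–B(OH)2 ester. The closest known reaction type is this same Petasis borono-Mannich three-component reaction of salicylaldehydes, secondary amines and electron-rich arylboronic acids to give 2-(α-aminobenzyl)phenols. No ring is closed, and the one new stereocentre (the benzhydryl CH) is left racemic on purpose because step 5 converts it into the CH2 of the target. Site selectivity on both rings is built into the precursors: the bond can form only at the former formyl carbon, lodged between OH and OMe of ring A where Friedel–Crafts benzylation of the parent resorcinol monoether would be disfavoured, and only at the boron-bearing carbon para to oxygen in ring C, so ortho/para isomers cannot arise. Chemoselectivity rests on the neutral boronic acid being unreactive towards the aldehyde, the stilbene and the vinylogous positions, so only the boronate held next to the iminium transfers aryl and the alkene, benzyl ethers and OMe are spectators. Molecular sieves, excess amine and boronic acid, and heat offset the slower iminium formation expected at this doubly ortho-substituted, electron-rich aldehyde.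

**Step 5**
Reactants: 10 (±)-2-{[4-(benzyloxy)phenyl](morpholin-4-yl)methyl}-5-{(E)-2-[2-(benzyloxy)phenyl]ethenyl}-3-methoxyphenol
Product: 12 2-(4-hydroxybenzyl)-5-[2-(2-hydroxyphenyl)ethyl]-3-methoxyphenol (target), via (±)-5-[2-(2-hydroxyphenyl)ethyl]-2-[(4-hydroxyphenyl)(morpholin-4-yl)methyl]-3-methoxyphenol 11 (not isolated)
Conditions: H2 (1–4 bar), 10% Pd/C, EtOH–AcOH, 50 °C
Reagents that add atoms: none
Why: Catalytic hydrogenation/hydrogenolysis should saturate the stilbene and cleave both O-benzyl ethers to give 11, whose protonated, doubly benzylic C–N bond, flanked by ortho- and para-hydroxyaryl groups, is then cleaved as is known for 2-(α-aminobenzyl)phenols and -naphthols; the morpholine ring C–N bonds, the OMe and the arenes are untouched.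

**Compound list**
1 | 4-bromo-2,6-dimethoxybenzaldehyde | COc1cc(Br)cc(OC)c1C=O | starting material
2 | (5-bromo-2-formyl-3-methoxyphenoxy)dichloroborane (carbonyl-chelated) | COc1cc(Br)cc(OB(Cl)Cl)c1C=O | intermediate
3 | 4-bromo-2-hydroxy-6-methoxybenzaldehyde | COc1cc(Br)cc(O)c1C=O | intermediate
4 | 2-(benzyloxy)benzaldehyde | O=Cc1ccccc1OCc1ccccc1 | starting material
5 | 1-(benzyloxy)-2-vinylbenzene | C=Cc1ccccc1OCc1ccccc1 | intermediate
6 | 4-{(E)-2-[2-(benzyloxy)phenyl]ethenyl}-2-hydroxy-6-methoxybenzaldehyde | COc1cc(/C=C/c2ccccc2OCc2ccccc2)cc(O)c1C=O | intermediate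
7 | morpholine | C1COCCN1 | starting material
8 | 4-(benzyloxy)phenylboronic acid | OB(O)c1ccc(OCc2ccccc2)cc1 | starting material
9 | zwitterionic morpholinium-ylidene (iminium) aryloxy[4-(benzyloxy)phenyl]dihydroxyboronate | COc1cc(/C=C/c2ccccc2OCc2ccccc2)cc(O[B-](O)(O)c2ccc(OCc3ccccc3)cc2)c1C=[N+]1CCOCC1 | intermediate
10 | (±)-2-{[4-(benzyloxy)phenyl](morpholin-4-yl)methyl}-5-{(E)-2-[2-(benzyloxy)phenyl]ethenyl}-3-methoxyphenol | COc1cc(/C=C/c2ccccc2OCc2ccccc2)cc(O)c1C(N1CCOCC1)c1ccc(OCc2ccccc2)cc1 | intermediate
11 | (±)-5-[2-(2-hydroxyphenyl)ethyl]-2-[(4-hydroxyphenyl)(morpholin-4-yl)methyl]-3-methoxyphenol | COc1cc(CCc2ccccc2O)cc(O)c1C(N1CCOCC1)c1ccc(O)cc1 | intermediate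
12 | 2-(4-hydroxybenzyl)-5-[2-(2-hydroxyphenyl)ethyl]-3-methoxyphenol | COc1cc(CCc2ccccc2O)cc(O)c1Cc1ccc(O)cc1 | target

**Step count**
Total steps: 5. Longest linear sequence: 4 (steps 1, 3, 4, 5).

**Steps most likely to fail**

Step 4. Iminium formation at the doubly ortho-substituted, electron-rich formyl group may be so slow that protodeboronation of the boronic acid wins. The fallback sets out from 6 and replaces the three-component event with a two-component organometallic addition. Commercial 4-(benzyloxy)phenylmagnesium bromide (over 2 equiv, the first consumed by the phenol; THF, 0 °C → rt) should add to the aldehyde. This gives (±)-2-{[4-(benzyloxy)phenyl](hydroxy)methyl}-5-{(E)-2-[2-(benzyloxy)phenyl]ethenyl}-3-methoxyphenol F1. Under the conditions of step 5 the benzhydrylic C–O bond of F1 is hydrogenolysed together with the alkene and the benzyl ethers. The route is rejoined at 12.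

Step 5. The reaction may stall after alkene saturation and O-debenzylation because the C–N hydrogenolysis is slow or the liberated amine poisons the catalyst. The fallback sets out from 10 and removes the amine by hydride instead of on the metal surface. Heating with excess NaBH4 in refluxing EtOH should expel morpholine thermally. This gives the o-quinone methide 6-[4-(benzyloxy)benzylidene]-3-{(E)-2-[2-(benzyloxy)phenyl]ethenyl}-5-methoxycyclohexa-2,4-dien-1-one F2. Hydride attacks F2 at the exocyclic carbon (reductive deamination of a phenolic Mannich base) to give 2-[4-(benzyloxy)benzyl]-5-{(E)-2-[2-(benzyloxy)phenyl]ethenyl}-3-methoxyphenol F3. Ordinary hydrogenation (H2, Pd/C, EtOAc–EtOH, rt) then reduces the alkene and cleaves the benzyl ethers. The route is rejoined at 12.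

Step 3. The catalyst may be deactivated by chelation to the salicylaldehyde unit, the styrene may polymerise thermally, or regiocontrol in the insertion may erode. The fallback sets out from 5 and 3 and builds the saturated bridge directly by a B-alkyl Suzuki–Miyaura coupling.
- Hydroboration of 5 with 9-BBN-H (THF, 0 °C → rt) gives 9-{2-[2-(benzyloxy)phenyl]ethyl}-9-borabicyclo[3.3.1]nonane F4.
- F4 is coupled with 3 (PdCl2(dppf), aq. K3PO4, THF–DMF, 50 °C) to give 4-{2-[2-(benzyloxy)phenyl]ethyl}-2-hydroxy-6-methoxybenzaldehyde F5.
- The conditions of step 4 with 7 and 8 then give (±)-2-{[4-(benzyloxy)phenyl](morpholin-4-yl)methyl}-5-{2-[2-(benzyloxy)phenyl]ethyl}-3-methoxyphenol F6.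
- The conditions of step 5 convert F6 into the target, and the route is rejoined at 12.

**Further compounds**
F1 | step 4 | (±)-2-{[4-(benzyloxy)phenyl](hydroxy)methyl}-5-{(E)-2-[2-(benzyloxy)phenyl]ethenyl}-3-methoxyphenol | COc1cc(/C=C/c2ccccc2OCc2ccccc2)cc(O)c1C(O)c1ccc(OCc2ccccc2)cc1
F2 | step 5 | 6-[4-(benzyloxy)benzylidene]-3-{(E)-2-[2-(benzyloxy)phenyl]ethenyl}-5-methoxycyclohexa-2,4-dien-1-one | COC1=CC(/C=C/c2ccccc2OCc2ccccc2)=CC(=O)C1=Cc1ccc(OCc2ccccc2)cc1
F3 | step 5 | 2-[4-(benzyloxy)benzyl]-5-{(E)-2-[2-(benzyloxy)phenyl]ethenyl}-3-methoxyphenol | COc1cc(/C=C/c2ccccc2OCc2ccccc2)cc(O)c1Cc1ccc(OCc2ccccc2)cc1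
F4 | step 3 | 9-{2-[2-(benzyloxy)phenyl]ethyl}-9-borabicyclo[3.3.1]nonane | c1ccccc1COc1ccccc1CCB1C2CCCC1CCC2
F5 | step 3 | 4-{2-[2-(benzyloxy)phenyl]ethyl}-2-hydroxy-6-methoxybenzaldehyde | COc1cc(CCc2ccccc2OCc2ccccc2)cc(O)c1C=O
F6 | step 3 | (±)-2-{[4-(benzyloxy)phenyl](morpholin-4-yl)methyl}-5-{2-[2-(benzyloxy)phenyl]ethyl}-3-methoxyphenol | COc1cc(CCc2ccccc2OCc2ccccc2)cc(O)c1C(N1CCOCC1)c1ccc(OCc2ccccc2)cc1
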